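Readings and results stem from a simulated flask from invented constants, noise included.

We rank these flasks by how much mono adduct survives its own decay, so we read that decay first.

| setting | epsilon | alpha | beta | Tuesday's | Thursday's | Sunday's |
|---|---|---|---|---|---|---|
| substrate | 0.28 M | 0.44 M | 0.20 M | 0.20 M | 0.20 M | 0.20 M |
| reagent | 0.22 M | 0.22 M | 0.44 M | 0.220 M | 0.220 M | 0.220 M |
| temperature | 0 °C | 25 °C | 0 °C | 45 °C | 25 °C | 5 °C |
| remark | run made earlier | run made earlier | run made earlier |  |  |  |
| time |  |  |  | 15 min | 15 min | 15 min |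

| run | time / min | mono adduct / % | substrate / % |
|---|---|---|---|
| epsilon | 8.00 | 28.6 | 63.4 |
| epsilon | 25.0 | 30.1 | 46.5 |
| epsilon | 40.0 | 26.3 | 42.6 |
| epsilon | 60.0 | 21.1 | 41.6 |
| epsilon | 90.0 | 15.6 | 41.1 |
| epsilon | 120 | 10.8 | 40.9 |
| alpha | 5.00 | 19.2 | 60.4 |
| alpha | 10.0 | 14.6 | 59.6 |
| alpha | 15.0 | 11.1 | 61.6 |
| alpha | 20.0 | 8.7 | 61.3 |
| alpha | 25.0 | 6.2 | 60.9 |
| alpha | 30.0 | 4.7 | 60.9 |
| beta | 10.0 | 35.4 | 29.4 |
| beta | 20.0 | 24.4 | 14.7 |
| beta | 30.0 | 16.1 | 8.0 |
| beta | 60.0 | 4.6 | 2.2 |
| beta | 120 | 1.0 | 0.4 |

(scatter of a reading: 0.5 percentage points)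

- the best flask by amount of mono adduct, in percent of the substrate charged; "all alike" if 1.5 percentage points covers them all (Tuesday's / Thursday's / Sunday's / all alike)
- amount of mono adduct at the end, in percent of the substrate charged, Tuesday's
- amount of mono adduct at the end, in percent of the substrate charged, Thursday's
- amount of mono adduct at the end, in percent of the substrate charged, Sunday's

In the alpha run, substrate stands still from 60.4% to 60.9%, yet mono adduct keeps falling. That fall, taken as first order once substrate has stopped moving, gives our tail constant: 0.0563 min⁻¹ at 25 °C. The epsilon run's flat stretch gives 0.0112 min⁻¹ at 0 °C. So over 15 min a share 84.6% survives the cold tail, against 43.0% at 25 °C.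

Now the bracket for Thursday's. For the ceiling, we grant it beta's peak reading, 35.4%, and start the decay at alpha's first reading, which gives 20.2%. For a working floor, a judgement and no strict bound, we take alpha's own reading at that time and temperature, 11.1%, although alpha had 0.500 equivalents of reagent and Thursday's has 1.10. Sunday's, near the cold tail, we place between epsilon's first reading, 28.6%, and 35.4%. Its floor stands above Thursday's ceiling, and Tuesday's is hotter still, so we back Sunday's.

The forecast names Sunday's, with 2.7%, 16% and 31% for Tuesday's, Thursday's and Sunday's, and both of its upper values sit inside our brackets; it calls the loss one “which needs no reagent”.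

The flasks give 1.27%, 12.3% and 31.3%, so Sunday's leads, and Thursday's lands inside its bracket.

    substrate + reagent → mono adduct + by-product (k = 0.0520 M⁻¹ s⁻¹, Ea = 58.0 kJ mol⁻¹)
    substrate + reagent → other mono adduct + by-product (k = 0.00290 M⁻¹ s⁻¹, Ea = 69.0 kJ mol⁻¹)
    reagent + mono adduct → bis adduct + by-product (k = 0.0730 M⁻¹ s⁻¹, Ea = 68.0 kJ mol⁻¹)
    reagent + other mono adduct → bis adduct + by-product (k = 0.0840 M⁻¹ s⁻¹, Ea = 59.0 kJ mol⁻¹)
    mono adduct + by-product → side product (k = 0.00590 M⁻¹ s⁻¹, Ea = 45.0 kJ mol⁻¹)
    (constants at 25 °C)

The tail constant is an averaged pseudo-first-order constant of the step from mono adduct + by-product to side product, for c(by-product) is not steady: in Thursday's it goes from 0.194 M at 7.50 min to 0.183 M at 15.0 min. In Thursday's, its constant times c(by-product) at 15.0 min gives 0.0647 min⁻¹, beside our 0.0563 min⁻¹. Tuesday's shows its weight: without this step it holds 23.6%, and without the step from reagent + mono adduct to bis adduct 19.6%, against 1.27%; the two act together.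

Sunday's flask at −10 °C is colder than the epsilon run, so we expect its tail constant below 0.0112 min⁻¹, which over 15 min means a surviving share above 84.6%. It gives 26.2% mono adduct with 0.371% side product, and 68% of the substrate is still unbound.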